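**Strategy.** The target is a 3,7-dioxabicyclo[3.3.0]octane (C1 carbinol, C5–H, endo aryl groups at C2 and C6). Both benzylic carbons are carried as lactone carbonyls, so everything rests on hydroxy dilactone 9. Its ring O3–C4–C5–C1–C2 is closed in one operation: the dianion of monocyclic lactone ester 7 (ring O7–C8–C1–C5–C6, C1 alkoxide, C2 methyl ester) adds formaldehyde at C5, forming C4–C5, and the new alkoxide O3 lactonises onto C2, forming O3–C2. The step exploits the cis C1–C5 fusion and the C1 alkoxide, which steers the electrophile syn to the ester. Double aryllithium addition and exo-face ionic hydrogenation then set C2 and C6.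

Key step: step 3

Remark: atoms are numbered as in 3,7-dioxabicyclo[3.3.0]octane (C1 = C–OH bridgehead, C2 and C6 = aryl-bearing carbons, C4 and C8 = CH2, C5 = C–H bridgehead). The structure as drawn is the (1S,2S,5R,6R) isomer, in which both aryl groups are endo (trans to the C1–OH and to the C5–H), and the route is built for this isomer.

Step 1
Reactants: 1 (R)-malic acid; 2 pivalaldehyde
Product: 3 2-[(2R,4R)-2-tert-butyl-5-oxo-1,3-dioxolan-4-yl]acetic acid
Conditions: TsOH (cat.), H2SO4 (cat.), pentane, reflux, Dean–Stark; recrystallisation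
Reagents that add atoms: none
Why: Acid-catalysed acetalisation of the α-hydroxy acid unit should give the five-membered dioxolanone, and the cis isomer (tert-butyl cis to the CH2CO2H arm) is the favoured, crystalline product, so the malic stereocentre fixes the acetal centre.

Step 2
Reactants: 3 2-[(2R,4R)-2-tert-butyl-5-oxo-1,3-dioxolan-4-yl]acetic acid; 4 formaldehyde
Product: 7 methyl (3S)-3-hydroxy-5-oxooxolane-3-carboxylate, via hydroxymethyl dioxolanone acid 5 (not isolated), via diol diester 6 (not isolated)
Conditions: LiN(SiMe3)2 (2.2 equiv), THF, −78 °C; CH2O (gas), −78 °C; then HCl, MeOH, 50 °C; concentrate; TsOH (cat.), PhMe, 70 °C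
Reagents that add atoms: methanol, CO
Why: Enolate aldol with self-regeneration of the stereocentre: the carboxylate–enolate dianion should take up formaldehyde trans to the tert-butyl group, so CH2OH replaces the original H with retention, after which acidic methanolysis removes the auxiliary and the primary alcohol closes the γ-lactone onto the CH2CO2Me arm.

Step 3
Reactants: 7 methyl (3S)-3-hydroxy-5-oxooxolane-3-carboxylate; 4 formaldehyde
Product: 9 (1S,5S)-1-hydroxy-3,7-dioxabicyclo[3.3.0]octane-2,6-dione, via aldol adduct 8 (not isolated)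
Conditions: LiN(SiMe3)2 (2.1 equiv), THF, −78 °C; CH2O (gas, 1.2 equiv), −78 to −20 °C; AcOH; then TsOH (cat.), PhMe, 60 °C
Reagents that add atoms: none
Why: Two equivalents of LiN(SiMe3)2 should convert 7 into its alkoxide–enolate dianion (the β-oxygen is an alkoxide, so no β-elimination can occur), the enolate carbon adds to monomeric formaldehyde, and the new primary alkoxide attacks the neighbouring methyl ester with loss of methoxide. The closest known reaction type is the Fráter–Seebach reaction of β-hydroxy ester and β-hydroxy-γ-lactone dianions, run here as an aldol addition followed by lactonisation. The ring O3–C4–C5–C1–C2 closes by 5-exo-trig acyl substitution of O3 on the C2 ester carbon, giving the cis-fused bicycle. The one new stereocentre (C5) is controlled by C1: the electrophile is expected to enter anti to the solvated lithium alkoxide, hence syn to the ester, and only this adduct can lactonise. The step needs mono-hydroxymethylation and this facial selectivity; the single enolisable CH2, stoichiometric formaldehyde at −78 °C and the cis-fused dilactone as the only ring-closed outlet secure them, because a trans adduct stays epimerisable at the lactone α-carbon and can drain into 9.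

Step 4
Reactants: 10 4-bromo-2-methoxyphenol
Product: 11 (4-bromo-2-methoxyphenoxy)(tert-butyl)dimethylsilane
Conditions: TBSCl, imidazole, DMF, rt
Reagents that add atoms: tert-butyldimethylsilyl chloride, CC(C)(C)[Si](C)(C)Cl
Why: Standard imidazole-mediated silylation of a phenol; no stereocentre is involved.

Step 5
Reactants: 9 (1S,5S)-1-hydroxy-3,7-dioxabicyclo[3.3.0]octane-2,6-dione; 11 (4-bromo-2-methoxyphenoxy)(tert-butyl)dimethylsilane
Product: 13 (1S,5S)-2,6-bis[4-(tert-butyldimethylsilyloxy)-3-methoxyphenyl]-3,7-dioxabicyclo[3.3.0]octane-1,2,6-triol (lactol epimers), via aryllithium 12 (not isolated)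
Conditions: 11 (3.3 equiv), n-BuLi (3.3 equiv), THF, −78 °C; then 9 in THF, −78 °C; AcOH, −78 °C
Reagents that add atoms: none
Why: Bromine–lithium exchange followed by aryllithium addition to γ-lactones, which should stop at the lactol alkoxide at −78 °C; one equivalent deprotonates the C1–OH, two add to C2 and C6, and the configuration of the two hemiketal carbons is irrelevant because both are reduced next.

Step 6
Reactants: 13 (1S,5S)-2,6-bis[4-(tert-butyldimethylsilyloxy)-3-methoxyphenyl]-3,7-dioxabicyclo[3.3.0]octane-1,2,6-triol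
Product: 14 (1S,2S,5R,6R)-2,6-bis[4-(tert-butyldimethylsilyloxy)-3-methoxyphenyl]-3,7-dioxabicyclo[3.3.0]octan-1-ol
Conditions: Et3SiH (6 equiv), BF3·OEt2 (3 equiv), CH2Cl2, −78 to −50 °C; Et3N quench at −78 °C
Reagents that add atoms: none
Why: Ionic hydrogenation of lactols: BF3·OEt2 should ionise each hemiketal to a 2-aryl oxocarbenium ion and Et3SiH should deliver hydride to the exo (convex) face of the cis-fused bicycle, cis to the C1–OH and to the C5–H, so both aryl groups end up endo and C2 (S) and C6 (R) are set under kinetic control.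

Step 7
Reactants: 14 (1S,2S,5R,6R)-2,6-bis[4-(tert-butyldimethylsilyloxy)-3-methoxyphenyl]-3,7-dioxabicyclo[3.3.0]octan-1-ol
Product: 15 (1S,2S,5R,6R)-2,6-bis(4-hydroxy-3-methoxyphenyl)-3,7-dioxabicyclo[3.3.0]octan-1-ol
Conditions: Bu4NF, AcOH, THF, 0 °C
Reagents that add atoms: none
Why: Fluoride cleavage of aryl silyl ethers; buffering with acetic acid should keep the phenoxides from opening the labile endo benzylic ethers, so no stereocentre is touched.

Compound list
1 | (R)-malic acid | OC(=O)C[C@@H](O)C(=O)O | starting material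
2 | pivalaldehyde | CC(C)(C)C=O | starting material
3 | 2-[(2R,4R)-2-tert-butyl-5-oxo-1,3-dioxolan-4-yl]acetic acid | OC(=O)C[C@H]1O[C@@H](C(C)(C)C)OC1=O | intermediate
4 | formaldehyde (monomeric gas from cracked paraformaldehyde) | C=O | starting material
5 | 2-[(2R,4S)-2-tert-butyl-4-(hydroxymethyl)-5-oxo-1,3-dioxolan-4-yl]acetic acid | OC(=O)C[C@@]1(CO)O[C@@H](C(C)(C)C)OC1=O | intermediate
6 | dimethyl (2S)-2-hydroxy-2-(hydroxymethyl)butanedioate | COC(=O)C[C@](O)(CO)C(=O)OC | intermediate
7 | methyl (3S)-3-hydroxy-5-oxooxolane-3-carboxylate | COC(=O)[C@]1(O)CC(=O)OC1 | intermediate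
8 | methyl (3S,4S)-3-hydroxy-4-(hydroxymethyl)-5-oxooxolane-3-carboxylate | COC(=O)[C@]1(O)[C@H](CO)C(=O)OC1 | intermediate
9 | (1S,5S)-1-hydroxy-3,7-dioxabicyclo[3.3.0]octane-2,6-dione | O=C1OC[C@@]2(O)[C@@H]1COC2=O | intermediate
10 | 4-bromo-2-methoxyphenol | COc1cc(Br)ccc1O | starting material
11 | (4-bromo-2-methoxyphenoxy)(tert-butyl)dimethylsilane | COc1cc(Br)ccc1O[Si](C)(C)C(C)(C)C | intermediate
12 | [4-(tert-butyldimethylsilyloxy)-3-methoxyphenyl]lithium | [Li]c1ccc(O[Si](C)(C)C(C)(C)C)c(OC)c1 | intermediate
13 | (1S,5S)-2,6-bis[4-(tert-butyldimethylsilyloxy)-3-methoxyphenyl]-3,7-dioxabicyclo[3.3.0]octane-1,2,6-triol (lactol epimers) | COc1cc(C2(O)OC[C@@]3(O)[C@@H]2COC3(O)c2ccc(O[Si](C)(C)C(C)(C)C)c(OC)c2)ccc1O[Si](C)(C)C(C)(C)C | intermediate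
14 | (1S,2S,5R,6R)-2,6-bis[4-(tert-butyldimethylsilyloxy)-3-methoxyphenyl]-3,7-dioxabicyclo[3.3.0]octan-1-ol | COc1cc([C@@H]2OC[C@@]3(O)[C@@H]2CO[C@H]3c2ccc(O[Si](C)(C)C(C)(C)C)c(OC)c2)ccc1O[Si](C)(C)C(C)(C)C | intermediate
15 | (1S,2S,5R,6R)-2,6-bis(4-hydroxy-3-methoxyphenyl)-3,7-dioxabicyclo[3.3.0]octan-1-ol | COc1cc([C@@H]2OC[C@@]3(O)[C@@H]2CO[C@H]3c2ccc(O)c(OC)c2)ccc1O | target

Total step count: 7. Longest linear sequence: 6 steps (steps 1, 2, 3, 5, 6, 7).

Steps most likely to fail

Step 3. The aldol may be reversible, may run a second time on the product, or may show poor facial selectivity at C5. The fallback sets out from 7: the same dianion is alkylated with benzyl chloromethyl ether, anti to the alkoxide, to give methyl (3S,4S)-4-[(benzyloxy)methyl]-3-hydroxy-5-oxooxolane-3-carboxylate F1. Hydrogenolysis (H2, Pd/C, EtOAc) frees the primary alcohol, which should lactonise on warming with TsOH, and the route is rejoined at 9.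

Step 5. The aryllithium may enolise the lactone at C5–H, or a lactol alkoxide may open to the ketone and take up a second aryl group. The fallback sets out from 9: aminolysis with MeNH(OMe)·HCl and AlMe3 opens both lactones to (2S,3S)-2-hydroxy-2,3-bis(hydroxymethyl)-N1,N4-dimethoxy-N1,N4-dimethylbutanediamide F2. Excess 12 (the three hydroxyls are deprotonated first) should give chelated tetrahedral adducts that cannot over-add; on quench they collapse to the diketone, which closes to the lactols, and the route is rejoined at 13.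

Step 6. The newly formed endo benzylic ethers may ionise under the Lewis acid, which would epimerise them toward exo aryl groups or lead to reductive ring opening. The fallback sets out from 13: desilylation (Bu4NF, AcOH) gives (1S,5S)-2,6-bis(4-hydroxy-3-methoxyphenyl)-3,7-dioxabicyclo[3.3.0]octane-1,2,6-triol F3, and selective phenol acylation (pivaloyl chloride, Et3N) gives the bis-pivalate of the bis-lactol F4, whose electron-poorer aryl groups disfavour benzylic ionisation. Reduction with Et3SiH and BF3·OEt2 should then give the bis-pivalate of the target F5, and K2CO3 in MeOH removes the esters, so the route is rejoined at 15.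

Further compounds
F1 | step 3 | methyl (3S,4S)-4-[(benzyloxy)methyl]-3-hydroxy-5-oxooxolane-3-carboxylate | COC(=O)[C@]1(O)[C@H](COCc2ccccc2)C(=O)OC1
F2 | step 5 | (2S,3S)-2-hydroxy-2,3-bis(hydroxymethyl)-N1,N4-dimethoxy-N1,N4-dimethylbutanediamide | CON(C)C(=O)[C@@H](CO)[C@](O)(CO)C(=O)N(C)OC
F3 | step 6 | (1S,5S)-2,6-bis(4-hydroxy-3-methoxyphenyl)-3,7-dioxabicyclo[3.3.0]octane-1,2,6-triol (lactol epimers) | COc1cc(C2(O)OC[C@@]3(O)[C@@H]2COC3(O)c2ccc(O)c(OC)c2)ccc1O
F4 | step 6 | [(1S,5S)-1,2,6-trihydroxy-3,7-dioxabicyclo[3.3.0]octane-2,6-diyl]bis(2-methoxy-4,1-phenylene) bis(2,2-dimethylpropanoate) (lactol epimers) | COc1cc(C2(O)OC[C@@]3(O)[C@@H]2COC3(O)c2ccc(OC(=O)C(C)(C)C)c(OC)c2)ccc1OC(=O)C(C)(C)C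
F5 | step 6 | [(1S,2S,5R,6R)-1-hydroxy-3,7-dioxabicyclo[3.3.0]octane-2,6-diyl]bis(2-methoxy-4,1-phenylene) bis(2,2-dimethylpropanoate) | COc1cc([C@@H]2OC[C@@]3(O)[C@@H]2CO[C@H]3c2ccc(OC(=O)C(C)(C)C)c(OC)c2)ccc1OC(=O)C(C)(C)C
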